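**Retrosynthetic overview**

1. Target 27 comes from diarylmethane 26 by hydrogenolysis of three benzyl ethers; the bridge CH2 of 26 comes from the carbonyl group of ortho-hydroxybenzophenone 23, removed through an ortho-quinone methide.
2. The strategy rests on ring B, where b6 (OMe), b1 (bridge carbon) and b2 (OH) are three neighbouring carbons and the arylethyl chain sits at b4, para to b1. Carbons b1 and b2 are therefore the two ends of an aryne flanked by the b6 methoxy group, and 23 is cut into ring B silyl triflate 12 and ring A benzoic acid 20; one step forms both the b2–O and the b1–C(bridge) bonds.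
3. Triflate 12 comes from 3-bromo-5-methoxyphenol 3 and styrene 2 by hydroboration/B-alkyl Suzuki–Miyaura coupling, then carbamate-directed silylation and triflation.
4. Acid 20 comes from methyl orsellinate 13 by 4-O-methylation, 2-O-benzylation, lateral benzylation with bromide 17 and saponification.
5. No ring is formed; rings A and B and both guaiacyl rings are bought and joined in the order guaiacyl–B, guaiacyl–A, then A–B.

Key step: step 11

Assumption: the target is achiral, so no stereocentre has to be set; 4-benzyloxy-3-methoxybenzyl alcohol 16 is taken as purchasable (it is otherwise two steps from vanillin).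

**Route**

Step 1
Reactants: 1 2-methoxy-4-vinylphenol
Product: 2 4-benzyloxy-3-methoxystyrene
Conditions: BnBr, K2CO3, DMF, rt
Reagents that add atoms: benzyl bromide, BrCc1ccccc1
Why: Williamson ether synthesis on the only acidic OH should proceed at room temperature, which keeps the polymerisable styrene intact.

Step 2
Reactants: 2 4-benzyloxy-3-methoxystyrene; 3 3-bromo-5-methoxyphenol
Product: 5 3-methoxy-5-[2-(4-benzyloxy-3-methoxyphenyl)ethyl]phenol, via B-alkyl-9-BBN borane 4 (not isolated)
Conditions: 9-BBN, THF, 0 °C to rt; then 3, Pd(dppf)Cl2 (5 mol%), aq K3PO4 (4 equiv), THF/DMF, 60 °C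
Reagents that add atoms: none
Why: Anti-Markovnikov hydroboration puts boron on the terminal carbon, and B-alkyl Suzuki–Miyaura coupling of the primary alkylborane with the aryl bromide (oxidative addition to zerovalent palladium, base-assisted transmetalation, reductive elimination) should tolerate the phenol, which is carried as its phenoxide with the extra base.

Step 3
Reactants: 5 3-methoxy-5-[2-(4-benzyloxy-3-methoxyphenyl)ethyl]phenol
Product: 6 3-methoxy-5-[2-(4-benzyloxy-3-methoxyphenyl)ethyl]phenyl N-isopropylcarbamate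
Conditions: i-PrNCO, Et3N (cat.), CH2Cl2, rt
Reagents that add atoms: isopropyl isocyanate, CC(C)N=C=O
Why: Base-catalysed addition of the phenol to the isocyanate gives the secondary carbamate, which serves as a strong ortho-directing group and can later be removed without strong nucleophiles.

Step 4
Reactants: 6 3-methoxy-5-[2-(4-benzyloxy-3-methoxyphenyl)ethyl]phenyl N-isopropylcarbamate
Product: 10 3-methoxy-5-[2-(4-benzyloxy-3-methoxyphenyl)ethyl]-2-(trimethylsilyl)phenyl N-isopropylcarbamate, via N-TBS carbamate 7 (not isolated), via C2 aryllithium 8 (not isolated), via N-TBS C-silyl carbamate 9 (not isolated)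
Conditions: TBSOTf, TMEDA, Et2O, 0 °C to rt; n-BuLi (2.2 equiv), TMEDA, −78 °C; TMSCl, −78 °C to rt; aq NaHSO4
Reagents that add atoms: chlorotrimethylsilane, C[Si](C)(C)Cl
Why: After N-silylation masks the N–H in the flask, directed ortho-metalation should occur at C2, the position flanked by the carbamate and methoxy groups and the most acidic site at −78 °C (benzyl ethers are tolerated under these conditions), and silyl quench followed by acidic work-up, which cleaves the N–Si bond, gives 10.

Step 5
Reactants: 10 3-methoxy-5-[2-(4-benzyloxy-3-methoxyphenyl)ethyl]-2-(trimethylsilyl)phenyl N-isopropylcarbamate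
Product: 12 3-methoxy-5-[2-(4-benzyloxy-3-methoxyphenyl)ethyl]-2-(trimethylsilyl)phenyl trifluoromethanesulfonate, via silylphenol 11 (not isolated)
Conditions: DBU, Et2NH, MeCN, 40 °C; then PhNTf2, rt
Reagents that add atoms: N-phenylbis(trifluoromethanesulfonimide), O=S(=O)(N(c1ccccc1)S(=O)(=O)C(F)(F)F)C(F)(F)F
Why: DBU removes the carbamate N–H and E1cB loss of isopropyl isocyanate (trapped by diethylamine as a urea) frees the phenoxide without breaking the C–Si bond, and sulfonyl transfer from PhNTf2 in the same flask gives the silyl triflate.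

Step 6
Reactants: 13 methyl orsellinate (methyl 2,4-dihydroxy-6-methylbenzoate)
Product: 14 methyl 2-hydroxy-4-methoxy-6-methylbenzoate
Conditions: MeI (1.05 equiv), K2CO3, acetone, rt
Reagents that add atoms: iodomethane, CI
Why: Williamson methylation should be selective for the 4-OH because the 2-OH is held in a hydrogen bond to the ester carbonyl and is much less nucleophilic.

Step 7
Reactants: 14 methyl 2-hydroxy-4-methoxy-6-methylbenzoate
Product: 15 methyl 2-benzyloxy-4-methoxy-6-methylbenzoate
Conditions: BnBr, K2CO3, DMF, 60 °C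
Reagents that add atoms: benzyl bromide, BrCc1ccccc1
Why: Williamson benzylation of the remaining chelated phenol proceeds on warming in a polar aprotic solvent.

Step 8
Reactants: 16 4-benzyloxy-3-methoxybenzyl alcohol
Product: 17 4-benzyloxy-3-methoxybenzyl bromide
Conditions: PBr3, CH2Cl2, 0 °C
Reagents that add atoms: phosphorus tribromide, BrP(Br)Br
Why: Bromide displaces the activated phosphite ester of the primary benzylic alcohol; the electron-rich bromide is used directly in step 9.

Step 9
Reactants: 15 methyl 2-benzyloxy-4-methoxy-6-methylbenzoate; 17 4-benzyloxy-3-methoxybenzyl bromide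
Product: 19 methyl 2-benzyloxy-4-methoxy-6-[2-(4-benzyloxy-3-methoxyphenyl)ethyl]benzoate, via benzylic lithium species 18 (not isolated)
Conditions: LDA (LiN(i-Pr)2, 1.1 equiv), THF, −78 °C; then 17, −78 to 0 °C
Reagents that add atoms: none
Why: Lateral lithiation of the ortho-toluate gives an ester-stabilised benzylic anion that should be alkylated by the reactive benzylic bromide (SN2), with the hindered ester and low temperature suppressing self-condensation.

Step 10
Reactants: 19 methyl 2-benzyloxy-4-methoxy-6-[2-(4-benzyloxy-3-methoxyphenyl)ethyl]benzoate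
Product: 20 2-benzyloxy-4-methoxy-6-[2-(4-benzyloxy-3-methoxyphenyl)ethyl]benzoic acid
Conditions: KOH, DMSO/H2O, 90 °C; then cold dilute HCl to pH 3
Reagents that add atoms: potassium hydroxide, [K+].[OH-]
Why: Saponification of the doubly ortho-substituted ester needs poorly solvated hydroxide in hot aqueous DMSO, conditions that benzyl and methyl aryl ethers withstand, and cold mild acidification avoids decarboxylation of the electron-rich acid.

Step 11
Reactants: 12 3-methoxy-5-[2-(4-benzyloxy-3-methoxyphenyl)ethyl]-2-(trimethylsilyl)phenyl trifluoromethanesulfonate; 20 2-benzyloxy-4-methoxy-6-[2-(4-benzyloxy-3-methoxyphenyl)ethyl]benzoic acid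
Product: 23 {2-benzyloxy-4-methoxy-6-[2-(4-benzyloxy-3-methoxyphenyl)ethyl]phenyl}{2-hydroxy-6-methoxy-4-[2-(4-benzyloxy-3-methoxyphenyl)ethyl]phenyl}methanone, via 3-methoxyaryne 21 (not isolated), via aryl anion ester 22 (not isolated)
Conditions: 12 (1.5 equiv), CsF (4 equiv), THF, 125 °C, sealed tube; then aq NH4Cl
Reagents that add atoms: none
Why: Fluoride attacks silicon of 12 and loss of triflate gives aryne 21 between b1 and b2, while acid 20 is present as its cesium carboxylate. The carboxylate oxygen adds to the aryne and the resulting aryl anion 22 attacks the ester carbonyl beside it, closing a transient four-membered benzoxetene alkoxide (4-exo-trig) that reopens by C–O cleavage to the phenoxide of 23, so no ring persists and no stereocentre is formed. The closest known reaction type is the fluoride-induced insertion of arynes into the C–O bond of aromatic carboxylic acids, which gives ortho-hydroxyaryl ketones. The step needs regioselective addition, and the inductively withdrawing methoxy group at b6 distorts the aryne so that the nucleophile bonds to the remote carbon b2 and the charge develops at b1, the chain at b4 being too far away to interfere. It also needs acyl transfer to outrun protonation of 22, which dry THF, excess CsF and the intramolecular course of the shift should favour even though the acyl carbon of 20 carries two ortho substituents. Benzyl and methyl ethers are inert to the aryne and to fluoride.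

Step 12
Reactants: 23 the ortho-hydroxybenzophenone of step 11
Product: 24 2-{2-benzyloxy-4-methoxy-6-[2-(4-benzyloxy-3-methoxyphenyl)ethyl]benzoyl}-3-methoxy-5-[2-(4-benzyloxy-3-methoxyphenyl)ethyl]phenyl ethyl carbonate
Conditions: ClCO2Et, Et3N, THF, 0 °C
Reagents that add atoms: ethyl chloroformate, CCOC(Cl)=O
Why: O-Acylation of the b2 phenol breaks its chelate to the ketone and installs the group that is later transferred and expelled.

Step 13
Reactants: 24 the aryl ethyl carbonate of step 12
Product: 26 2-{2-benzyloxy-4-methoxy-6-[2-(4-benzyloxy-3-methoxyphenyl)ethyl]benzyl}-3-methoxy-5-[2-(4-benzyloxy-3-methoxyphenyl)ethyl]phenol, via ortho-quinone methide 25 (not isolated)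
Conditions: NaBH4, THF/H2O, 0 °C to rt
Reagents that add atoms: none
Why: In this ortho-hydroxy-assisted deoxygenation of an aryl ketone, hydride reduction gives a benzylic alkoxide that takes over the ethoxycarbonyl group, the freed phenoxide expels ethyl carbonate to form ortho-quinone methide 25, and a second hydride adds to its exocyclic carbon.

Step 14
Reactants: 26 the tribenzyl diarylmethane of step 13
Product: 27 2-{2-hydroxy-4-methoxy-6-[2-(4-hydroxy-3-methoxyphenyl)ethyl]benzyl}-3-methoxy-5-[2-(4-hydroxy-3-methoxyphenyl)ethyl]phenol (CNP0079001.0)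
Conditions: H2 (1 atm), 10% Pd/C, EtOAc/MeOH, rt
Reagents that add atoms: none
Why: Catalytic hydrogenolysis should cleave the three benzyl aryl ethers while the diarylmethane and bibenzyl C–C bonds and the methyl ethers remain untouched.

**Compound list**

1 | 2-methoxy-4-vinylphenol | C=Cc1ccc(O)c(OC)c1 | starting material
2 | 4-benzyloxy-3-methoxystyrene | C=Cc1ccc(OCc2ccccc2)c(OC)c1 | intermediate
3 | 3-bromo-5-methoxyphenol | COc1cc(O)cc(Br)c1 | starting material
4 | B-[2-(4-benzyloxy-3-methoxyphenyl)ethyl]-9-borabicyclo[3.3.1]nonane | COc1cc(CCB2C3CCCC2CCC3)ccc1OCc1ccccc1 | intermediate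
5 | 3-methoxy-5-[2-(4-benzyloxy-3-methoxyphenyl)ethyl]phenol | COc1cc(O)cc(CCc2ccc(OCc3ccccc3)c(OC)c2)c1 | intermediate
6 | 3-methoxy-5-[2-(4-benzyloxy-3-methoxyphenyl)ethyl]phenyl N-isopropylcarbamate | COc1cc(OC(=O)NC(C)C)cc(CCc2ccc(OCc3ccccc3)c(OC)c2)c1 | intermediate
7 | N-(tert-butyldimethylsilyl) derivative of carbamate 6 | COc1cc(OC(=O)N(C(C)C)[Si](C)(C)C(C)(C)C)cc(CCc2ccc(OCc3ccccc3)c(OC)c2)c1 | intermediate
8 | C2 aryllithium of 7 (lithium between the methoxy and carbamate carbons) | COc1cc(CCc2ccc(OCc3ccccc3)c(OC)c2)cc(OC(=O)N(C(C)C)[Si](C)(C)C(C)(C)C)c1[Li] | intermediate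
9 | N-(tert-butyldimethylsilyl) C2-trimethylsilyl carbamate | COc1cc(CCc2ccc(OCc3ccccc3)c(OC)c2)cc(OC(=O)N(C(C)C)[Si](C)(C)C(C)(C)C)c1[Si](C)(C)C | intermediate
10 | 3-methoxy-5-[2-(4-benzyloxy-3-methoxyphenyl)ethyl]-2-(trimethylsilyl)phenyl N-isopropylcarbamate | COc1cc(CCc2ccc(OCc3ccccc3)c(OC)c2)cc(OC(=O)NC(C)C)c1[Si](C)(C)C | intermediate
11 | 3-methoxy-5-[2-(4-benzyloxy-3-methoxyphenyl)ethyl]-2-(trimethylsilyl)phenol | COc1cc(CCc2ccc(OCc3ccccc3)c(OC)c2)cc(O)c1[Si](C)(C)C | intermediate
12 | 3-methoxy-5-[2-(4-benzyloxy-3-methoxyphenyl)ethyl]-2-(trimethylsilyl)phenyl trifluoromethanesulfonate | COc1cc(CCc2ccc(OCc3ccccc3)c(OC)c2)cc(OS(=O)(=O)C(F)(F)F)c1[Si](C)(C)C | intermediate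
13 | methyl orsellinate | COC(=O)c1c(C)cc(O)cc1O | starting material
14 | methyl 2-hydroxy-4-methoxy-6-methylbenzoate | COC(=O)c1c(C)cc(OC)cc1O | intermediate
15 | methyl 2-benzyloxy-4-methoxy-6-methylbenzoate | COC(=O)c1c(C)cc(OC)cc1OCc1ccccc1 | intermediate
16 | 4-benzyloxy-3-methoxybenzyl alcohol | COc1cc(CO)ccc1OCc1ccccc1 | starting material
17 | 4-benzyloxy-3-methoxybenzyl bromide | COc1cc(CBr)ccc1OCc1ccccc1 | intermediate
18 | laterally lithiated ester 15 (benzylic lithium species) | COC(=O)c1c(C[Li])cc(OC)cc1OCc1ccccc1 | intermediate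
19 | methyl 2-benzyloxy-4-methoxy-6-[2-(4-benzyloxy-3-methoxyphenyl)ethyl]benzoate | COC(=O)c1c(OCc2ccccc2)cc(OC)cc1CCc1ccc(OCc2ccccc2)c(OC)c1 | intermediate
20 | 2-benzyloxy-4-methoxy-6-[2-(4-benzyloxy-3-methoxyphenyl)ethyl]benzoic acid | O=C(O)c1c(OCc2ccccc2)cc(OC)cc1CCc1ccc(OCc2ccccc2)c(OC)c1 | intermediate
21 | 3-methoxy-5-[2-(4-benzyloxy-3-methoxyphenyl)ethyl]benzyne (ring B aryne, triple bond b1–b2) | COC1=CC(CCc2ccc(OCc3ccccc3)c(OC)c2)=CC#C1 | intermediate
22 | cesium salt of the b1 aryl anion of the b2 aryl ester of acid 20 | [Cs+].COc1cc(CCc2ccc(OCc3ccccc3)c(OC)c2)cc(OC(=O)c2c(OCc3ccccc3)cc(OC)cc2CCc2ccc(OCc3ccccc3)c(OC)c2)[c-]1 | intermediate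
23 | {2-benzyloxy-4-methoxy-6-[2-(4-benzyloxy-3-methoxyphenyl)ethyl]phenyl}{2-hydroxy-6-methoxy-4-[2-(4-benzyloxy-3-methoxyphenyl)ethyl]phenyl}methanone | COc1cc(OCc2ccccc2)c(C(=O)c2c(O)cc(CCc3ccc(OCc4ccccc4)c(OC)c3)cc2OC)c(CCc2ccc(OCc3ccccc3)c(OC)c2)c1 | intermediate
24 | ethyl carbonate of 23 at the b2 oxygen | COc1cc(OCc2ccccc2)c(C(=O)c2c(OC(=O)OCC)cc(CCc3ccc(OCc4ccccc4)c(OC)c3)cc2OC)c(CCc2ccc(OCc3ccccc3)c(OC)c2)c1 | intermediate
25 | ring B ortho-quinone methide (exocyclic alkene geometry not defined) | COC1=CC(CCc2ccc(OCc3ccccc3)c(OC)c2)=CC(=O)C1=Cc1c(OCc2ccccc2)cc(OC)cc1CCc1ccc(OCc2ccccc2)c(OC)c1 | intermediate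
26 | 2-{2-benzyloxy-4-methoxy-6-[2-(4-benzyloxy-3-methoxyphenyl)ethyl]benzyl}-3-methoxy-5-[2-(4-benzyloxy-3-methoxyphenyl)ethyl]phenol | COc1cc(OCc2ccccc2)c(Cc2c(O)cc(CCc3ccc(OCc4ccccc4)c(OC)c3)cc2OC)c(CCc2ccc(OCc3ccccc3)c(OC)c2)c1 | intermediate
27 | 2-{2-hydroxy-4-methoxy-6-[2-(4-hydroxy-3-methoxyphenyl)ethyl]benzyl}-3-methoxy-5-[2-(4-hydroxy-3-methoxyphenyl)ethyl]phenol (CNP0079001.0) | COc1cc(O)c(Cc2c(O)cc(CCc3ccc(O)c(OC)c3)cc2OC)c(CCc2ccc(O)c(OC)c2)c1 | target

**Step count**

Total steps: 14. Longest linear sequence: 9 steps (steps 1 to 5, then 11 to 14).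

**Steps most likely to fail**

Step 11. The aryl anion formed next to the new ester may be protonated by bifluoride before it reaches the carbonyl carbon, which is shielded by both ortho substituents of ring A, so the reaction could stop at simple O-arylation; the product phenoxide could also be arylated a second time. The fallback makes the ring A–ring B bond by carbonyl addition of an ortho-lithiated ring B ether; it sets out from ester 19 and phenol 5 and comes back at 26. Ester 19 is reduced with LiAlH4 (THF, 0 °C) to 2-benzyloxy-4-methoxy-6-[2-(4-benzyloxy-3-methoxyphenyl)ethyl]benzyl alcohol F1, which MnO2 (CH2Cl2, rt) should oxidise to 2-benzyloxy-4-methoxy-6-[2-(4-benzyloxy-3-methoxyphenyl)ethyl]benzaldehyde F2. Phenol 5 is converted with MOMCl and i-Pr2NEt into its methoxymethyl ether F3. n-BuLi/TMEDA (THF, 0 °C) should lithiate F3 between its two oxygen substituents, and addition to F2 at −78 °C should give the racemic diarylcarbinol F4. Ionic hydrogenation (Et3SiH, TFA, CH2Cl2, −20 °C) of the doubly stabilised benzhydryl cation should give the methoxymethyl ether of 26 F5, and HCl in MeOH then frees the b2 phenol to reach 26.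

Step 13. Hydride delivery to a carbonyl buried between four ortho substituents may be slow, so that attack at the carbonate carbonyl simply returns 23 and the quinone methide relay never starts. The fallback replaces the base-mediated relay by stepwise reduction and acid-mediated deoxygenation; it sets out from 23 and comes back at 26. LiAlH4 (THF, 0 °C to reflux) should reduce the aluminium-chelated ketone of 23 to the racemic diarylcarbinol F6, and Et3SiH/TFA (CH2Cl2, 0 °C) should reduce its benzhydryl cation to 26.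

Step 9. The lithiated toluate may condense with unreacted ester, and the electron-rich benzylic bromide may be consumed by base-induced side reactions, leaving low conversion to 19. The fallback traps the same anion with an aldehyde, which reacts faster and irreversibly through lactonisation, and it also bypasses the hindered saponification of step 10; it sets out from 15 and 16 and comes back at 20. Alcohol 16 is oxidised with MnO2 (CH2Cl2) to 4-benzyloxy-3-methoxybenzaldehyde F7. Ester 15 is lithiated as before (LDA, THF, −78 °C) and F7 is added; the alkoxide should close onto the ester to give racemic 8-benzyloxy-3-(4-benzyloxy-3-methoxyphenyl)-6-methoxy-3,4-dihydroisocoumarin F8. t-BuOK in DMSO at rt should open the lactone by E1cB elimination to (E)-2-benzyloxy-4-methoxy-6-[2-(4-benzyloxy-3-methoxyphenyl)vinyl]benzoic acid F9, and diimide (TsNHNH2, NaOAc, THF/H2O, reflux) should saturate the stilbene without touching the benzyl ethers to give 20.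

**Further compounds**

F1 | step 11 | 2-benzyloxy-4-methoxy-6-[2-(4-benzyloxy-3-methoxyphenyl)ethyl]benzyl alcohol | OCc1c(OCc2ccccc2)cc(OC)cc1CCc1ccc(OCc2ccccc2)c(OC)c1
F2 | step 11 | 2-benzyloxy-4-methoxy-6-[2-(4-benzyloxy-3-methoxyphenyl)ethyl]benzaldehyde | O=Cc1c(OCc2ccccc2)cc(OC)cc1CCc1ccc(OCc2ccccc2)c(OC)c1
F3 | step 11 | 1-[2-(4-benzyloxy-3-methoxyphenyl)ethyl]-3-methoxy-5-(methoxymethoxy)benzene | COCOc1cc(OC)cc(CCc2ccc(OCc3ccccc3)c(OC)c2)c1
F4 | step 11 | racemic {2-benzyloxy-4-methoxy-6-[2-(4-benzyloxy-3-methoxyphenyl)ethyl]phenyl}{2-methoxy-6-(methoxymethoxy)-4-[2-(4-benzyloxy-3-methoxyphenyl)ethyl]phenyl}methanol | COCOc1cc(CCc2ccc(OCc3ccccc3)c(OC)c2)cc(OC)c1C(O)c1c(OCc2ccccc2)cc(OC)cc1CCc1ccc(OCc2ccccc2)c(OC)c1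
F5 | step 11 | methoxymethyl ether of 26 | COCOc1cc(CCc2ccc(OCc3ccccc3)c(OC)c2)cc(OC)c1Cc1c(OCc2ccccc2)cc(OC)cc1CCc1ccc(OCc2ccccc2)c(OC)c1
F6 | step 13 | racemic {2-benzyloxy-4-methoxy-6-[2-(4-benzyloxy-3-methoxyphenyl)ethyl]phenyl}{2-hydroxy-6-methoxy-4-[2-(4-benzyloxy-3-methoxyphenyl)ethyl]phenyl}methanol | COc1cc(OCc2ccccc2)c(C(O)c2c(O)cc(CCc3ccc(OCc4ccccc4)c(OC)c3)cc2OC)c(CCc2ccc(OCc3ccccc3)c(OC)c2)c1
F7 | step 9 | 4-benzyloxy-3-methoxybenzaldehyde | COc1cc(C=O)ccc1OCc1ccccc1
F8 | step 9 | racemic 8-benzyloxy-3-(4-benzyloxy-3-methoxyphenyl)-6-methoxy-3,4-dihydroisocoumarin | O=C1OC(c2ccc(OCc3ccccc3)c(OC)c2)Cc2cc(OC)cc(OCc3ccccc3)c21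
F9 | step 9 | (E)-2-benzyloxy-4-methoxy-6-[2-(4-benzyloxy-3-methoxyphenyl)vinyl]benzoic acid | O=C(O)c1c(OCc2ccccc2)cc(OC)cc1/C=C/c1ccc(OCc2ccccc2)c(OC)c1
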